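The slowness of the alder flask can be held in one number, and it reads best from what is left, not from what is made.

| flask | electrophile | nucleophile | buffer base | buffer acid | scavenger | remark | time |
|---|---|---|---|---|---|---|---|
| alder | 20 mM | 2.5 equiv | 2 equiv | 1 equiv | 1 equiv | the very flask that is asked about, followed so far |  |
| larch | 30 mM | 2.5 equiv | 2 equiv | 1 equiv | 1 equiv | run made earlier |  |
| flask | 20 mM | 2.50 equiv | 2.00 equiv | 1.00 equiv | 1.00 equiv |  | 25 min |

| run | time / min | electrophile / % | target / % |
|---|---|---|---|
| alder | 1.00 | 94.6 | 6.1 |
| alder | 2.00 | 88.1 | 12.1 |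
| alder | 3.00 | 82.6 | 17.2 |
| alder | 4.00 | 77.4 | 22.9 |
| alder | 5.00 | 72.1 | 26.2 |
| larch | 4.00 | 68.6 | 29.6 |
| larch | 8.00 | 47.8 | 48.7 |
| larch | 10.0 | 41.9 | 55.5 |
| larch | 15.0 | 28.4 | 67.8 |
| larch | 20.0 | 18.9 | 73.4 |

(standard deviation of a reading: 0.5 percentage points)

- the numbers in the tables scatter by 0.5 percentage points (one standard deviation)
- the earlier runs do not show the pH; that part of a forecast is a guess

- part of the electrophile that has reacted at 25 min
- pH of the solution at 25 min

We assume that each electrophile takes one nucleophile and that the rate follows both amounts. The surplus of nucleophile then stays at 1.50 equivalents, and the ratio of nucleophile left to electrophile left starts at 2.50. The natural logarithm of that ratio, counted from its start, climbs steadily. The last larch reading, 18.9% left after 20.0 min, gives 1.42 L mol⁻¹ min⁻¹. This is the pace, a second-order rate constant: the climb per minute, per unit of starting electrophile and per equivalent of surplus. The last alder reading gives 1.39 L mol⁻¹ min⁻¹.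

For alder the logarithm climbs 0.0425 min⁻¹. By this reckoning the curve of electrophile left starts falling at 0.0708 min⁻¹ of the charge. We reckon half left at 11.1 min, where left and reacted cross. We reckon a quarter left at 24.2 min, so the second halving takes 13.1 min, longer than the first. The reckoned curve bends gently, with no sharp knee. On this reckoning electrophile is the limiting reagent, and the curve runs towards zero while nucleophile levels at 60.0% of its charge. At 25 min we reckon 24.1% left, so 75.9% reacted. The readings show no pH, and we reckon none.

The forecast says 75% reacted, below our figure, and pH 6.9, with the words “I guess near 7, so this is weak”.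

Alder gives 76.0% reacted and pH 9.36.

    buffer acid ⇌ buffer base + acid, settled at all times (K = 3.20 × 10⁻¹⁰ M)
    electrophile + target → side product (k = 0.00579 L mol⁻¹ s⁻¹)
    nucleophile + leaving group ⇌ idle adduct, settled at all times (K = 22.0 L mol⁻¹)
    electrophile + nucleophile → acid + target + leaving group (k = 0.0223 L mol⁻¹ s⁻¹)
    protonated nucleophile ⇌ nucleophile + acid, settled at all times (K = 6.30 × 10⁻⁷ M)
    scavenger + leaving group → scavenged by-product (k = 2.50 L mol⁻¹ s⁻¹)

The same pace at 8.0 mM of electrophile, with equivalents and time held, reckons 46.9% reacted, and that flask gives 46.0%. Alder has not come to rest at 25 min: 24.0% of the electrophile still stands. After 250 min the part reacted is >99.9%, target has gone from 69.3% to 88.0%, and free scavenger has fallen from 29.7% to 5.99%. Side product, counted as two, has gone from 6.70% to 12.0%.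

The readings were generated by integration from invented constants, noise included.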